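## Retrosynthetic overview
1. The last bond made is the benzylic CH2–NMe2 bond (C–N). This takes 2,5,6-tribromo-1-methylgramine back to 2,5,6-tribromo-1,3-dimethylindole and dimethylamine, joined by a direct C(sp3)–H amination.
2. The three C–Br bonds (C2, then C6, then C5) come from one exhaustive electrophilic bromination of 1,3-dimethylindole.
3. The N1–CH3 bond (second C–N bond) comes from N-methylation of 3-methylindole (skatole).
4. No ring is formed and no C–C bond is made, because the indole bicycle with its C3 carbon is bought as skatole.

Assumption: the target has no stereocentre (it is achiral), so there is no enantiomer to select and no SMILES carries a stereodescriptor.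

## Route

Step 1
Reactants: 1 3-methylindole (skatole)
Product: 2 1,3-dimethylindole
Conditions: KOH (powdered), MeI (1.2 equiv), DMSO, rt
Reagents that add atoms: iodomethane CI
Why: KOH/DMSO deprotonates N–H and the dissociated indolide is methylated on nitrogen by SN2 with MeI (Heaney–Ley-type indole N-alkylation), the C3 position being already substituted; no stereocentre is formed.

Step 2
Reactants: 2 1,3-dimethylindole
Product: 5 2,5,6-tribromo-1,3-dimethylindole, via 2-bromo-1,3-dimethylindole 3 (not isolated), via 2,6-dibromo-1,3-dimethylindole 4 (not isolated)
Conditions: NBS (3.05 equiv), silica gel, CH2Cl2, dark, 0 °C → rt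
Reagents that add atoms: N-bromosuccinimide O=C1CCC(=O)N1Br
Why: Electrophilic aromatic bromination (SEAr) with silica-activated NBS in the dark takes a 1,3-dialkylindole at C2 (C3 attack, 1,2-Br shift), then C6 (conjugated with the C2=C3 enamine), then C5 (para to N1), while C4 and C7 are peri-shielded by the two methyl groups and each Br slows further attack, so three equivalents stop at 5; no stereocentre is formed.

Step 3
Reactants: 5 2,5,6-tribromo-1,3-dimethylindole; 6 dimethylamine
Product: 9 2,5,6-tribromo-1-methylgramine, via N-bromodimethylamine 7 (not isolated), via 2,5,6-tribromo-3-(bromomethyl)-1-methylindole 8 (not isolated)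
Conditions: (a) 6 (40% aq., 1.1 equiv), NBS (1.1 equiv), CH2Cl2, 0 °C, phase cut, MgSO4 (cold solution of 7); (b) TFA (3 equiv), 5, N2, 450 nm LED, 0 °C; (c) K2CO3 (6 equiv), 6 (1 equiv more), MeCN, 0 °C → rt
Reagents that add atoms: none
Why: Proposed new method: an intermolecular Hofmann–Löffler–Freytag-type C(sp3)–H amination in which protonated 7 is photolysed to Me2NH•+/Br•, these electrophilic radicals abstract H from the weakest C–H (the indol-3-yl CH3, every reactive ring site being blocked or deactivated by Br), the benzylic radical takes Br from 7 to give 8 while the released amine is parked as its oxidation-proof ammonium salt, and K2CO3 then frees that amine to displace bromide through the 2-bromo-3-methyleneindoleninium ion (a polar C3-ipso-bromination/HBr-loss path leads to the same cation), so one reagent delivers both the oxidant and the nitrogen; the closest known reaction types are the intramolecular Hofmann–Löffler–Freytag reaction, Minisci-type N-haloammonium C–H halogenation, and Wohl–Ziegler bromination followed by amine alkylation; no stereocentre is formed.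

## Compound list
1 | 3-methylindole (skatole) | Cc1c[nH]c2ccccc12 | starting material
2 | 1,3-dimethylindole | Cc1cn(C)c2ccccc12 | intermediate
3 | 2-bromo-1,3-dimethylindole | Cc1c(Br)n(C)c2ccccc12 | intermediate
4 | 2,6-dibromo-1,3-dimethylindole | Cc1c(Br)n(C)c2cc(Br)ccc12 | intermediate
5 | 2,5,6-tribromo-1,3-dimethylindole | Cc1c(Br)n(C)c2cc(Br)c(Br)cc12 | intermediate
6 | dimethylamine | CNC | starting material
7 | N-bromodimethylamine | CN(C)Br | intermediate
8 | 2,5,6-tribromo-3-(bromomethyl)-1-methylindole | BrCc1c(Br)n(C)c2cc(Br)c(Br)cc12 | intermediate
9 | 2,5,6-tribromo-1-methylgramine | CN(C)Cc1c(Br)n(C)c2cc(Br)c(Br)cc12 | target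

Total step count: 3. Longest linear sequence: 3.

## Steps most likely to fail

**Step 3 (the proposed new step).**
- Risks:
  - The strongly electrophilic N-bromoammonium ion may brominate C4 or C7.
  - H-abstraction may occur at N–CH3.
  - The side chain may over-brominate to CHBr2.
  - Product 9 may be quaternised by 8.
- Fallback (known chemistry, a different logic of C–H oxidation to the carbonyl followed by reductive amination): the fallback sets out from 5. DDQ (2.2 equiv) in THF/H2O oxidises the 3-methyl group to 2,5,6-tribromo-1-methylindole-3-carbaldehyde F5. This aldehyde is condensed with 6 and reduced with NaBH(OAc)3 in 1,2-dichloroethane at 0 °C to rt, kept cold so the amine does not displace the C2 bromide. The fallback rejoins the route at 9.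

**Step 2.**
- Risks:
  - C3 attack may lead on to side-chain substitution or oxindole formation.
  - The third bromination may stall or give mixed regioisomers.
- Fallback (regiocontrol by an electron-withdrawing C3 group instead of innate indole reactivity): the fallback sets out from 2. DDQ in wet THF gives 1-methylindole-3-carbaldehyde F2. Br2 in AcOH is steered by the formyl group to C5 and C6 and gives 5,6-dibromo-1-methylindole-3-carbaldehyde F3. Reductive amination with 6 and NaBH(OAc)3 gives 5,6-dibromo-1-methylgramine F4. NBS in AcOH/HCO2H, with the side-chain amine protonated, brominates C2 last. The fallback rejoins the route at 9.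

**Step 1.**
- Risks (low):
  - Some C-methylation to the 3,3-dimethylindolenine.
  - Loss of the volatile, air-sensitive 2.
- Fallback (reversed order): the fallback sets out from 1. Bromination first with NBS on silica gel (3.05 equiv) gives 2,5,6-tribromo-3-methyl-1H-indole F1. Its much more acidic N–H is then methylated cleanly with MeI/K2CO3 in DMF. The fallback rejoins the route at 5.

## Further compounds
F1 | step 1 | 2,5,6-tribromo-3-methyl-1H-indole | Cc1c(Br)[nH]c2cc(Br)c(Br)cc12
F2 | step 2 | 1-methylindole-3-carbaldehyde | Cn1cc(C=O)c2ccccc12
F3 | step 2 | 5,6-dibromo-1-methylindole-3-carbaldehyde | Cn1cc(C=O)c2cc(Br)c(Br)cc12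
F4 | step 2 | 5,6-dibromo-1-methylgramine | CN(C)Cc1cn(C)c2cc(Br)c(Br)cc12
F5 | step 3 | 2,5,6-tribromo-1-methylindole-3-carbaldehyde | Cn1c(Br)c(C=O)c2cc(Br)c(Br)cc12
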